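**Strategy.** The cycloheptane (ring A) is disconnected at the bond between the angeloyloxy carbon C5 and the quaternary carbinol C1: C5–O, C1–OH and the C2 crotonoyl ketone form an α-oxygenated aldol unit. A potassium enolate of an acyclic α-silyloxy enone therefore closes ring A by intramolecular aldol addition to a C5 aldehyde, creating C1 and C5 in one operation with the ketone, tertiary oxygen and secondary carbinol in place. The precursor is a keto-aldehyde whose two arms sit cis on the preformed γ-lactone (ring B), made from a cyclopentene-fused lactone by unsymmetrical ozonolysis, Evans aldol and acyl-anion chain extension.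

Key step: step 15

Remarks on the chemistry:
- Numbering: ring A = cycloheptane C1, C5, C6, C7, C8, C9, C10; ring B = γ-lactone O–C12(=O)–C11–C7–C6. C1 carries OH and the chain C2(=O)–C3=C4–C15; C5 carries the angelate; C8 is CH2; C9 is CH–OH; C10 is CH–CH3; C11 is the lactone α-carbon.
- Assumption: (S)-2-(cyclopent-2-en-1-yl)acetic acid is taken as a catalogue compound (the racemate is sold and resolvable).
- C1 is formed unselectively in step 12 and erased by enolisation in step 15. Compounds 22–25 are therefore C1-epimer pairs, and their SMILES leave C1 open.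

Step 1
Reactants: 1 (S)-2-(cyclopent-2-en-1-yl)acetic acid
Product: 2 iodolactone (3aS,6R,6aR)-6-iodohexahydro-2H-cyclopenta[b]furan-2-one
Conditions: I2, KI, NaHCO3, H2O/THF, 0 °C to rt, dark
Reagents that add atoms: iodine, [I][I]
Why: Iodolactonisation, in which the carboxylate opens the iodonium ion at the neighbouring ring carbon from the face of the side chain, so the cis ring fusion (C6 from C7) is enforced and iodine ends trans to oxygen.

Step 2
Reactants: 2 iodolactone
Product: 3 allylic lactone (3aS,6aR)-3,3a,4,6a-tetrahydro-2H-cyclopenta[b]furan-2-one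
Conditions: DBU, THF, reflux
Reagents that add atoms: none
Why: E2 dehydroiodination, where the only antiperiplanar hydrogen sits on C9 (H6 is syn to iodine), so the C5=C9 alkene forms next to the oxygen-bearing ring-fusion carbon.

Step 3
Reactants: 3 allylic lactone
Product: 5 exo-methyl lactone (3S,3aS,6aS)-3-methyl-3,3a,4,6a-tetrahydro-2H-cyclopenta[b]furan-2-one, via lactone lithium enolate 4 (not isolated)
Conditions: LiN(iPr)2 (LDA), THF, −78 °C; MeI, −78 to −40 °C
Reagents that add atoms: iodomethane, CI
Why: Enolate alkylation on the convex face of the cis-fused bicyclic enolate should give the exo methyl group, i.e. the C11 epimer of what is needed.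

Step 4
Reactants: 5 exo-methyl lactone
Product: 7 endo-methyl lactone (3R,3aS,6aS)-3-methyl-3,3a,4,6a-tetrahydro-2H-cyclopenta[b]furan-2-one, via methylated lactone lithium enolate 6 (not isolated)
Conditions: LiN(iPr)2 (LDA), THF, −78 °C; then AcOH in THF, −78 °C
Reagents that add atoms: none
Why: Kinetic protonation of the planar enolate from the convex face pushes the methyl to the concave face and sets C11 (the contra-thermodynamic epimer, so later steps avoid equilibrating base).

Step 5
Reactants: 7 endo-methyl lactone
Product: 10 acetal aldehyde 2-[(2R,3S,4R)-2-(dimethoxymethyl)-4-methyl-5-oxooxolan-3-yl]acetaldehyde, via aldehyde methoxy hydroperoxide 8 (not isolated), via acetal methoxy hydroperoxide 9 (not isolated)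
Conditions: O3, CH2Cl2/MeOH (5:1), −78 °C; TsOH·H2O, rt; NaHCO3 then Me2S, rt
Reagents that add atoms: ozone, O=[O+][O-]; methanol, CO
Why: Unsymmetrical ozonolysis with terminus differentiation: the primary ozonide should fragment with the carbonyl oxide at C9, remote from the electron-withdrawing lactone oxygen, so methanol traps C9 as the methoxy hydroperoxide while the C5 aldehyde is acetalised, and Me2S then unveils only the C9 aldehyde.

Step 6
Reactants: 10 acetal aldehyde; 11 (S)-4-benzyl-3-propionyl-1,3-oxazolidin-2-one
Product: 14 syn-aldol imide (4S)-4-benzyl-3-[(2S,3R)-4-[(2R,3S,4R)-2-(dimethoxymethyl)-4-methyl-5-oxooxolan-3-yl]-3-hydroxy-2-methylbutanoyl]-1,3-oxazolidin-2-one, via boron enolate 12 (not isolated), via boron aldolate 13 (not isolated)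
Conditions: Bu2BOTf, Et3N, CH2Cl2, 0 °C; then 10, −78 to 0 °C; pH 7 buffer, MeOH, 30% H2O2, 0 °C
Reagents that add atoms: none
Why: Evans syn aldol, in which the (Z)-boron enolate reacts through a Zimmerman–Traxler chair and the auxiliary fixes the enolate face, setting C10 (S) and C9 (R) independently of the remote lactone centres.

Step 7
Reactants: 14 syn-aldol imide
Product: 15 silyl ether imide (C9–OTBS)
Conditions: TBSOTf, 2,6-lutidine, CH2Cl2, −78 to 0 °C
Reagents that add atoms: tert-butyldimethylsilyl triflate, CC(C)(C)[Si](C)(C)OS(=O)(=O)C(F)(F)F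
Why: Standard silylation of the secondary hydroxyl, to which lactone, acetal and imide are inert.

Step 8
Reactants: 15 silyl ether imide
Product: 16 thioester S-ethyl (2S,3R)-3-[(tert-butyldimethylsilyl)oxy]-4-[(2R,3S,4R)-2-(dimethoxymethyl)-4-methyl-5-oxooxolan-3-yl]-2-methylbutanethioate
Conditions: EtSH, n-BuLi, THF, 0 °C; then 15, 0 °C to rt
Reagents that add atoms: ethanethiol, CCS
Why: Thiolate cleavage of the N-acyl oxazolidinone at the exocyclic carbonyl; the weakly basic thiolate should leave the lactone and its C11 centre untouched.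

Step 9
Reactants: 16 thioester
Product: 17 aldehyde (2S,3R)-3-[(tert-butyldimethylsilyl)oxy]-4-[(2R,3S,4R)-2-(dimethoxymethyl)-4-methyl-5-oxooxolan-3-yl]-2-methylbutanal
Conditions: Et3SiH, Pd/C (10%), acetone, rt
Reagents that add atoms: none
Why: Fukuyama reduction of the thioester to the aldehyde under neutral conditions that spare lactone, acetal and silyl ether and should not epimerise C10.

Step 10
Reactants: 18 but-2-yn-1-ol
Product: 19 1-methoxybut-2-yne
Conditions: NaH, MeI, THF, 0 °C to rt
Reagents that add atoms: iodomethane, CI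
Why: Williamson ether synthesis on a primary propargylic alkoxide.

Step 11
Reactants: 19 1-methoxybut-2-yne
Product: 20 1-methoxybuta-1,2-diene
Conditions: KOtBu (0.1 equiv), DMSO, 20 °C; distillation
Reagents that add atoms: none
Why: Base-mediated propargyl-to-allenyl ether isomerisation through the oxygen-stabilised propargylic anion, held at the allene stage by catalytic base and low temperature.

Step 12
Reactants: 17 aldehyde; 20 1-methoxybuta-1,2-diene
Product: 23 α'-hydroxy enone acetal (C9–OTBS, C1–OH, (E)-crotonoyl ketone, C5 dimethyl acetal; C1 epimers), via lithiated methoxybutadiene 21 (not isolated), via lithium alkoxide adduct 22 (not isolated)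
Conditions: 20, n-BuLi, THF, −78 to −40 °C; 17, −78 °C; then 1 M HCl, THF, 0 °C
Reagents that add atoms: water, O
Why: The α-lithiated alkoxyallene is a crotonoyl anion equivalent that should add to the aldehyde far faster than to the lactone at −78 °C, and mild acid hydrolysis of the allenyl enol ether gives the conjugated (E)-enone; the C1 configuration is irrelevant.

Step 13
Reactants: 23 α'-hydroxy enone acetal
Product: 24 hydroxy keto aldehyde (C5 aldehyde free; C1 epimers)
Conditions: PPTS, acetone/H2O (10:1), 50 °C
Reagents that add atoms: water, O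
Why: Acid-catalysed acetal hydrolysis; the buffered acid is chosen to spare the secondary silyl ether while still cleaving the acetal deactivated by the adjacent lactone oxygen.

Step 14
Reactants: 24 hydroxy keto aldehyde
Product: 25 trimethylsilyl ether keto aldehyde (C1–OSiMe3; C1 epimers)
Conditions: TMSCl, imidazole, CH2Cl2, 0 °C
Reagents that add atoms: chlorotrimethylsilane, C[Si](C)(C)Cl
Why: Silylation of the α-hydroxy ketone gives a non-chelating, temporary O1 protecting group, so one equivalent of base suffices in step 15 and the enolate geometry is not dictated by chelation.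

Step 15
Reactants: 25 trimethylsilyl ether keto aldehyde
Product: 28 bicyclic diol (3R,3aS,5R,6S,7S,8S,8aR)-7-[(2E)-but-2-enoyl]-5-[(tert-butyldimethylsilyl)oxy]-7,8-dihydroxy-3,6-dimethyloctahydro-2H-cyclohepta[b]furan-2-one, via potassium enolate 26 (not isolated), via potassium aldolate 27 (not isolated)
Conditions: KN(SiMe3)2 (1.1 equiv), THF (0.005 M), −78 °C; AcOH, −78 °C; then citric acid, MeOH, 0 °C
Reagents that add atoms: none
Why: KN(SiMe3)2 removes the C1 hydrogen, the only α-hydrogen of the C2 ketone (the other flank is vinylic), and potassium enolate 26 adds to the C5 aldehyde in an intramolecular aldol addition, the known amide-base aldol cyclisation of keto-aldehydes, through a closed Zimmerman–Traxler transition state. Ring A closes in the 7-(enolexo)-exo-trig mode, helped by ring B, which holds the aldehyde on C6 and the enolate-bearing chain on C7 cis to each other. C1 is set by allylic 1,3-strain: the C10 hydrogen eclipses the tetrasubstituted enolate, the tether through C9 brings C5 to the face opposite the C10 methyl, and O1 therefore ends cis and the crotonoyl group trans to that methyl. C5 is set by the enolate geometry: hexamethyldisilazide bases are expected to place the larger α-substituent (branched C10) syn to O–K and the non-chelating OSiMe3 group anti to it, so in the chair the aldehyde oxygen lies anti to the C1–O bond and also anti to the C6–O bond (Cornforth-type dipole minimisation), which gives the trans C1–O/C5–O and trans C5–O/C6–O relationships with all carbon substituents of ring A equatorial. The step needs α'- over γ-deprotonation of the enone and ketone over aldehyde or lactone enolisation, which the α-oxygen-acidified C1–H, one equivalent of base at −78 °C and high dilution should secure; a chelated enolate would invert C5, which is why O1 carries a silyl and not an alkyl ether. Citric acid in methanol removes the trimethylsilyl group from whichever oxygen holds it, so any O1-to-O5 silyl shift is without consequence.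

Step 16
Reactants: 28 bicyclic diol; 29 angelic acid
Product: 31 angelate silyl ether (C5–O-angeloyl, C1–OH, C9–OTBS), via mixed anhydride 30 (not isolated)
Conditions: 29, 2,4,6-trichlorobenzoyl chloride, Et3N, toluene, rt; then 28, toluene, 70 °C
Reagents that add atoms: none
Why: Mixed-anhydride (Yamaguchi-type) esterification without a nucleophilic amine catalyst, which should avoid Z-to-E isomerisation of the angeloyl unit; only the secondary C5 hydroxyl reacts, the tertiary C1 hydroxyl being too hindered.

Step 17
Reactants: 31 angelate silyl ether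
Product: 32 target (3R,3aS,5R,6S,7S,8S,8aR)-7-[(2E)-but-2-enoyl]-5,7-dihydroxy-3,6-dimethyl-2-oxooctahydro-2H-cyclohepta[b]furan-8-yl (2Z)-2-methylbut-2-enoate
Conditions: HF·pyridine, pyridine/THF, 0 °C to rt
Reagents that add atoms: none
Why: Fluoride-mediated desilylation of the secondary silyl ether under buffered, non-basic conditions that should leave both enoates, the lactone and the β-acyloxy ketone intact.

**Compound list**
1 | (S)-2-(cyclopent-2-en-1-yl)acetic acid | OC(=O)C[C@@H]1CCC=C1 | starting material
2 | iodolactone (3aS,6R,6aR)-6-iodohexahydro-2H-cyclopenta[b]furan-2-one | I[C@H]1[C@@H]2OC(=O)C[C@@H]2CC1 | intermediate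
3 | allylic lactone (3aS,6aR)-3,3a,4,6a-tetrahydro-2H-cyclopenta[b]furan-2-one | O=C1C[C@@H]2CC=C[C@@H]2O1 | intermediate
4 | lactone lithium enolate (not isolated) | [Li]OC1=C[C@@H]2CC=C[C@@H]2O1 | intermediate
5 | exo-methyl lactone (3S,3aS,6aS) | O=C1[C@@H](C)[C@@H]2CC=C[C@@H]2O1 | intermediate
6 | methylated lactone lithium enolate (not isolated) | [Li]OC1=C(C)[C@@H]2CC=C[C@@H]2O1 | intermediate
7 | endo-methyl lactone (3R,3aS,6aS) | O=C1[C@H](C)[C@@H]2CC=C[C@@H]2O1 | intermediate
8 | aldehyde methoxy hydroperoxide (not isolated; hydroperoxy carbon unassigned) | O=C[C@@H]1OC(=O)[C@H](C)[C@@H]1CC(OC)OO | intermediate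
9 | acetal methoxy hydroperoxide (not isolated) | COC(OC)[C@@H]1OC(=O)[C@H](C)[C@@H]1CC(OC)OO | intermediate
10 | acetal aldehyde 2-[(2R,3S,4R)-2-(dimethoxymethyl)-4-methyl-5-oxooxolan-3-yl]acetaldehyde | COC(OC)[C@@H]1OC(=O)[C@H](C)[C@@H]1CC=O | intermediate
11 | (S)-4-benzyl-3-propionyl-1,3-oxazolidin-2-one | CCC(=O)N1[C@@H](Cc2ccccc2)COC1=O | starting material
12 | (Z)-dibutylboron enolate of 11 (not isolated) | C/C=C(\OB(CCCC)CCCC)N1[C@@H](Cc2ccccc2)COC1=O | intermediate
13 | boron aldolate (not isolated) | COC(OC)[C@@H]1OC(=O)[C@H](C)[C@@H]1C[C@@H](OB(CCCC)CCCC)[C@H](C)C(=O)N1[C@@H](Cc2ccccc2)COC1=O | intermediate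
14 | syn-aldol imide (C10 S, C9 R) | COC(OC)[C@@H]1OC(=O)[C@H](C)[C@@H]1C[C@@H](O)[C@H](C)C(=O)N1[C@@H](Cc2ccccc2)COC1=O | intermediate
15 | silyl ether imide (C9–OTBS) | COC(OC)[C@@H]1OC(=O)[C@H](C)[C@@H]1C[C@@H](O[Si](C)(C)C(C)(C)C)[C@H](C)C(=O)N1[C@@H](Cc2ccccc2)COC1=O | intermediate
16 | S-ethyl thioester | COC(OC)[C@@H]1OC(=O)[C@H](C)[C@@H]1C[C@@H](O[Si](C)(C)C(C)(C)C)[C@H](C)C(=O)SCC | intermediate
17 | C1 aldehyde | COC(OC)[C@@H]1OC(=O)[C@H](C)[C@@H]1C[C@@H](O[Si](C)(C)C(C)(C)C)[C@H](C)C=O | intermediate
18 | but-2-yn-1-ol | CC#CCO | starting material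
19 | 1-methoxybut-2-yne | CC#CCOC | intermediate
20 | 1-methoxybuta-1,2-diene | COC=C=CC | intermediate
21 | 1-lithio-1-methoxybuta-1,2-diene (not isolated) | [Li]C(OC)=C=CC | intermediate
22 | lithium alkoxide adduct (not isolated; C1 and allene axis unassigned) | COC(OC)[C@@H]1OC(=O)[C@H](C)[C@@H]1C[C@@H](O[Si](C)(C)C(C)(C)C)[C@H](C)C(O[Li])C(OC)=C=CC | intermediate
23 | α'-hydroxy enone acetal (C1 epimers) | COC(OC)[C@@H]1OC(=O)[C@H](C)[C@@H]1C[C@@H](O[Si](C)(C)C(C)(C)C)[C@H](C)C(O)C(=O)/C=C/C | intermediate
24 | hydroxy keto aldehyde (C1 epimers) | O=C[C@@H]1OC(=O)[C@H](C)[C@@H]1C[C@@H](O[Si](C)(C)C(C)(C)C)[C@H](C)C(O)C(=O)/C=C/C | intermediate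
25 | trimethylsilyl ether keto aldehyde (C1 epimers) | O=C[C@@H]1OC(=O)[C@H](C)[C@@H]1C[C@@H](O[Si](C)(C)C(C)(C)C)[C@H](C)C(O[Si](C)(C)C)C(=O)/C=C/C | intermediate
26 | potassium enolate, C10 syn to O–K (not isolated) | O=C[C@@H]1OC(=O)[C@H](C)[C@@H]1C[C@@H](O[Si](C)(C)C(C)(C)C)[C@H](C)/C(O[Si](C)(C)C)=C(\O[K])/C=C/C | intermediate
27 | potassium aldolate (not isolated) | [K]O[C@H]1[C@@H]2OC(=O)[C@H](C)[C@@H]2C[C@@H](O[Si](C)(C)C(C)(C)C)[C@H](C)[C@@]1(O[Si](C)(C)C)C(=O)/C=C/C | intermediate
28 | bicyclic diol (C1–OH, C5–OH, C9–OTBS) | O[C@H]1[C@@H]2OC(=O)[C@H](C)[C@@H]2C[C@@H](O[Si](C)(C)C(C)(C)C)[C@H](C)[C@@]1(O)C(=O)/C=C/C | intermediate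
29 | angelic acid, (Z)-2-methylbut-2-enoic acid | C/C=C(/C)C(=O)O | starting material
30 | angelic 2,4,6-trichlorobenzoic anhydride (not isolated) | C/C=C(/C)C(=O)OC(=O)c1c(Cl)cc(Cl)cc1Cl | intermediate
31 | angelate silyl ether | C/C=C(/C)C(=O)O[C@H]1[C@@H]2OC(=O)[C@H](C)[C@@H]2C[C@@H](O[Si](C)(C)C(C)(C)C)[C@H](C)[C@@]1(O)C(=O)/C=C/C | intermediate
32 | target | C/C=C(/C)C(=O)O[C@H]1[C@@H]2OC(=O)[C@H](C)[C@@H]2C[C@@H](O)[C@H](C)[C@@]1(O)C(=O)/C=C/C | target

**Totals.** Total step count: 17. Longest linear sequence: 15 steps (1 to 32 through steps 1–9 and 12–17; steps 10–11 prepare allene 20).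

**Steps most likely to fail**

1. Step 15 (ring closure). Facial selectivity at the C5 aldehyde may erode if the enolate adopts the chelation-type geometry with O1 syn to O–K, which would lead to the C5 epimer. γ-Deprotonation of the crotonoyl unit or enolisation of the aldehyde may also compete. The fallback decouples C5 from the cyclisation. It sets out from 28 as whatever C5-epimer mixture is obtained. Dess–Martin periodinane (NaHCO3, CH2Cl2) would oxidise only the secondary C5 carbinol, so both epimers converge on the C5 ketone F1, whose C1 centre is quaternary and cannot enolise. Me4NBH(OAc)3 in AcOH/MeCN at −30 °C would then bind the free tertiary C1 hydroxyl and deliver hydride to the C5 ketone on the face of that hydroxyl (hydroxyl-directed reduction; the conjugated C2 ketone is much less reactive). This gives the trans diol and returns to 28.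

2. Step 5 (ozonolysis). The primary ozonide may fragment with incomplete regiocontrol, so that part of the material carries the acetal and the free aldehyde at the wrong termini. The fallback differentiates the termini after the cleavage. It sets out from 7: ozonolysis with reductive work-up (O3, CH2Cl2, −78 °C; Me2S) would give the dialdehyde F2, and exhaustive acetalisation (HC(OMe)3, TsOH, MeOH) the bis(dimethyl acetal) F3. Mild hydrolysis (AcOH/H2O/THF, rt) should then cleave only the C9 acetal, because the C5 acetal is deactivated by the adjacent lactone oxygen. This returns to 10.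

3. Step 16 (angeloylation). The angeloyl unit may isomerise to the tigloyl unit during carboxyl activation, and the hindered C5 hydroxyl may acylate so slowly that 28 opens by retro-aldol on heating with amine. The fallback makes the ester from the metal alkoxide formed in the ring closure. It sets out from 25: the cyclisation of step 15 is run as before and the potassium aldolate is trapped at −78 °C with angelic anhydride (a catalogue compound; alkoxide acylation needs neither activation nor a nucleophilic catalyst) to give the O1-trimethylsilyl angelate F4. Work-up with citric acid in MeOH removes the trimethylsilyl group and returns to 31.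

**Further compounds**
F1 | step 15 | C5 ketone (β-diketone) derived from 28 and its C5 epimer | O=C1[C@@H]2OC(=O)[C@H](C)[C@@H]2C[C@@H](O[Si](C)(C)C(C)(C)C)[C@H](C)[C@@]1(O)C(=O)/C=C/C
F2 | step 5 | dialdehyde (C5 and C9 aldehydes on the lactone) | O=C[C@@H]1OC(=O)[C@H](C)[C@@H]1CC=O
F3 | step 5 | bis(dimethyl acetal) | COC(OC)[C@@H]1OC(=O)[C@H](C)[C@@H]1CC(OC)OC
F4 | step 16 | O1-trimethylsilyl angelate | C/C=C(/C)C(=O)O[C@H]1[C@@H]2OC(=O)[C@H](C)[C@@H]2C[C@@H](O[Si](C)(C)C(C)(C)C)[C@H](C)[C@@]1(O[Si](C)(C)C)C(=O)/C=C/C
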